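**Assumption:** the SMILES is read as the (3S,4R,6R,7S,8R,9R,10R,12S,13R) isomer; locants C1 (alkyne CH) to C15 (ethyl CH3) are used below, and unnumbered reagents are ordinary commercial chemicals.

**Retrosynthetic overview**
- The bridging C4–O–C7 ether and the C8–Br bond are made last, by 5-exo bromoetherification of a (Z)-C7=C8 alkene with the C4 hydroxyl of a preformed oxolane.
- The (Z)-alkene comes from a Wittig union of a C1–C7 oxolanylmethyl phosphonium salt with a C8–C15 dibromo-oxane aldehyde.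
- The 3,5-dibromo-oxane is made in one step from a skipped epoxy-alkene and Br2 (new epoxide-relay dibromo-cyclisation); the epoxide comes from Sharpless epoxidation of (2E,5E)-octa-2,5-dien-1-ol, itself from (E)-hex-3-en-1-ol.
- The oxolane is made by Shi epoxidation of an (E)-enyne chlorohydrin and 5-endo epoxide opening; the chlorohydrin comes from (R)-epichlorohydrin and acetylene.
- Ring order: oxane (C9–O–C13), then oxolane (C3–O–C6), then the bridging oxolane (C4–O–C7).

**Route**

Step 1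
Reactants: 1 (E)-hex-3-en-1-ol
Product: 3 ethyl (2E,5E)-octa-2,5-dienoate, via (E)-hex-3-enal 2 (not isolated)
Conditions: IBX, Ph3P=CHCO2Et, DMSO, rt
Reagents that add atoms: ethyl (triphenylphosphoranylidene)acetate, CCOC(=O)C=P(c1ccccc1)(c1ccccc1)c1ccccc1
Why: One-pot IBX oxidation/Wittig olefination traps the isomerisation-prone β,γ-unsaturated aldehyde as it forms, and the stabilised ylide gives the (2E)-enoate while the (5E) geometry is carried over from 1.

Step 2
Reactants: 3 ethyl (2E,5E)-octa-2,5-dienoate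
Product: 4 (2E,5E)-octa-2,5-dien-1-ol
Conditions: DIBAL-H (2.3 equiv), CH2Cl2, −78 → 0 °C; Rochelle salt
Reagents that add atoms: none
Why: DIBAL-H 1,2-reduction of an α,β-unsaturated ester gives the allylic alcohol under non-basic conditions that leave the skipped diene unconjugated.

Step 3
Reactants: 4 (2E,5E)-octa-2,5-dien-1-ol
Product: 5 [(2S,3S)-3-[(2E)-pent-2-en-1-yl]oxiran-2-yl]methanol
Conditions: Ti(OiPr)4 (10 mol%), L-(+)-DIPT (12 mol%), t-BuOOH, 4 Å MS, CH2Cl2, −20 °C
Reagents that add atoms: tert-butyl hydroperoxide, CC(C)(C)OO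
Why: Sharpless asymmetric epoxidation reacts only at the allylic alkene, and L-(+)-tartrate gives the (2S,3S)-trans-epoxide, which sets C9 and the configuration at C10 that is later inverted.

Step 4
Reactants: 5 [(2S,3S)-3-[(2E)-pent-2-en-1-yl]oxiran-2-yl]methanol
Product: 7 [(2S,3R,5S,6R)-3,5-dibromo-6-ethyloxan-2-yl]methanol, via epoxonium bromide 6 (not isolated)
Conditions: Br2 (1.0 equiv, added over 2 h), HFIP–CH2Cl2 (1:4), 0.01 M, −30 °C
Reagents that add atoms: bromine, BrBr
Why: Proposed new method: the C12=C13 bromonium can be reached by the oxirane oxygen only at C13 (five-membered transition state; attack at C12 would need a fused oxetane), giving bicyclic epoxonium 6 with Br anti to the new C–O bond and the ethyl group on the face away from the fused oxirane carbon, and bromide then opens 6 at C10 with inversion (C9 is deactivated by the adjacent CH2OH, whose own participation would require a trans-fused ring), so the oxygen ends on C9 and C13 and all four substituents are equatorial; HFIP hydrogen-bonds bromide and slows direct dibromide formation, and the closest known reactions are bromonium-initiated epoxide-opening cascades terminated by oxygen nucleophiles and 5-endo halo-etherification of (E)-homoallylic alcohols.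

Step 5
Reactants: 7 [(2S,3R,5S,6R)-3,5-dibromo-6-ethyloxan-2-yl]methanol
Product: 8 (2S,3R,5S,6R)-3,5-dibromo-6-ethyloxane-2-carbaldehyde
Conditions: Dess–Martin periodinane, CH2Cl2, rt; used crude
Reagents that add atoms: none
Why: Dess–Martin oxidation is neutral, so the β-bromo aldehyde does not eliminate, and the formyl group is already in the favoured equatorial position.

Step 6
Reactants: 9 (R)-epichlorohydrin
Product: 10 (2R)-1-chloropent-4-yn-2-ol
Conditions: acetylene, n-BuLi, THF, −78 °C; BF3·OEt2; then 9, −78 °C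
Reagents that add atoms: acetylene, C#C
Why: BF3-promoted acetylide opening of the epoxide (Yamaguchi–Hirao alkynylation) occurs at the CH2 terminus at −78 °C, so the chloride and the stereocentre (later C6) are untouched.

Step 7
Reactants: 10 (2R)-1-chloropent-4-yn-2-ol
Product: 12 (2R,4E)-1-chloro-5-iodopent-4-en-2-ol, via alkenylzirconocene 11 (not isolated)
Conditions: Cp2Zr(H)Cl (2.2 equiv), THF, 0 °C → rt; then I2, 0 °C
Reagents that add atoms: iodine, II
Why: Schwartz hydrozirconation adds syn with Zr at the terminal carbon (one equivalent is used up by the hydroxyl) and iodinolysis proceeds with retention, giving the (E)-vinyl iodide.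

Step 8
Reactants: 12 (2R,4E)-1-chloro-5-iodopent-4-en-2-ol
Product: 13 (2R,4E)-1-chloro-7-(trimethylsilyl)hept-4-en-6-yn-2-ol
Conditions: ethynyltrimethylsilane, Pd(PPh3)2Cl2 (2 mol%), CuI (4 mol%), Et3N, THF, rt
Reagents that add atoms: ethynyltrimethylsilane, C#C[Si](C)(C)C
Why: Sonogashira coupling of a vinyl iodide proceeds with retention of the (E) geometry under conditions too mild to close the chlorohydrin.

Step 9
Reactants: 13 (2R,4E)-1-chloro-7-(trimethylsilyl)hept-4-en-6-yn-2-ol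
Product: 15 (2S,3R,5R)-5-(chloromethyl)-2-[2-(trimethylsilyl)ethynyl]oxolan-3-ol, via epoxide 14 (not isolated)
Conditions: D-fructose-derived Shi ketone (30 mol%), Oxone, K2CO3, Bu4NHSO4, MeCN–DMM–aq. buffer (pH ≈ 10), 0 °C, 2 h; then CSA (10 mol%), CH2Cl2, rt
Reagents that add atoms: Oxone (potassium peroxymonosulfate), [K+].[O-]S(=O)(=O)OO
Why: Shi asymmetric epoxidation of the conjugated (E)-enyne gives the (3R,4R)-epoxide under catalyst control, and acid-catalysed 5-endo anti opening at the propargylic C3 by the C6 hydroxyl (the 4-exo mode would give an oxetane) inverts C3, placing the C4 hydroxyl trans to the alkynyl group and cis to CH2Cl.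

Step 10
Reactants: 15 (2S,3R,5R)-5-(chloromethyl)-2-[2-(trimethylsilyl)ethynyl]oxolan-3-ol
Product: 17 {[(2R,4R,5S)-4-hydroxy-5-[2-(trimethylsilyl)ethynyl]oxolan-2-yl]methyl}triphenylphosphonium iodide, via iodide 16 (not isolated)
Conditions: NaI (2 equiv), PPh3 (1.5 equiv), MeCN, sealed tube, 100 °C, 48–72 h
Reagents that add atoms: triphenylphosphine, c1ccc(cc1)P(c1ccccc1)c1ccccc1; sodium iodide, [Na+].[I-]
Why: Finkelstein exchange followed by SN2 quaternisation of PPh3 at the primary carbon gives the salt under neutral conditions that touch no stereocentre.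

Step 11
Reactants: 17 {[(2R,4R,5S)-4-hydroxy-5-[2-(trimethylsilyl)ethynyl]oxolan-2-yl]methyl}triphenylphosphonium iodide; 8 (2S,3R,5S,6R)-3,5-dibromo-6-ethyloxane-2-carbaldehyde
Product: 21 (2S,3R,5R)-5-[(Z)-2-[(2S,3R,5S,6R)-3,5-dibromo-6-ethyloxan-2-yl]ethenyl]-2-ethynyloxolan-3-ol, via O-silyl phosphonium iodide 18 (not isolated), via ylide 19 (not isolated), via silylated (Z)-alkene 20 (not isolated)
Conditions: Et2NSiMe3, THF, rt, then evaporate; KHMDS (1.05 equiv), THF, −78 °C; 8, −78 → 0 °C; then K2CO3, MeOH, rt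
Reagents that add atoms: none
Why: Transient O-silylation avoids an oxido ylide, the salt-free Wittig reaction of the non-stabilised ylide gives the (Z)-alkene under kinetic control at −78 °C (addition to the aldehyde outruns α-deprotonation), and methanolysis then removes both silyl groups.

Step 12
Reactants: 21 (2S,3R,5R)-5-[(Z)-2-[(2S,3R,5S,6R)-3,5-dibromo-6-ethyloxan-2-yl]ethenyl]-2-ethynyloxolan-3-ol
Product: 22 (1R,3S,4R,6S)-3-[(R)-bromo[(2R,3R,5S,6R)-3,5-dibromo-6-ethyloxan-2-yl]methyl]-6-ethynyl-2,5-dioxabicyclo[2.2.1]heptane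
Conditions: NBS (1.1 equiv), HFIP–CH2Cl2 (1:4), −20 → 0 °C
Reagents that add atoms: N-bromosuccinimide, O=C1CCC(=O)N1Br
Why: In this 5-exo bromoetherification the cis C4 hydroxyl attacks C7 while Br+ adds anti at C8 (attack at C8 is disfavoured by the oxane oxygen and C10–Br next to it), so the (Z) geometry fixes the C7/C8 relative configuration, and the expected rotamer (ring oxygen eclipsing the alkene, Br+ anti to the C5 methylene) gives (7S,8R) with C8 endo.

**Compound list**
1 | (E)-hex-3-en-1-ol | OCC/C=C/CC | starting material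
2 | (E)-hex-3-enal | O=CC/C=C/CC | intermediate
3 | ethyl (2E,5E)-octa-2,5-dienoate | CCOC(=O)/C=C/C/C=C/CC | intermediate
4 | (2E,5E)-octa-2,5-dien-1-ol | OC/C=C/C/C=C/CC | intermediate
5 | [(2S,3S)-3-[(2E)-pent-2-en-1-yl]oxiran-2-yl]methanol | OC[C@@H]1O[C@H]1C/C=C/CC | intermediate
6 | epoxonium bromide: 3-bromo-2-ethyl-6-(hydroxymethyl)-1-oxoniabicyclo[3.1.0]hexane bromide (oxirane carbons as in 5; Br and ethyl trans; ethyl on the face opposite the fused oxirane carbon) | [Br-].OC[C@H]1[C@@H]2C[C@H](Br)[C@@H](CC)[O+]12 | intermediate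
7 | [(2S,3R,5S,6R)-3,5-dibromo-6-ethyloxan-2-yl]methanol | OC[C@@H]1O[C@H](CC)[C@@H](Br)C[C@H]1Br | intermediate
8 | (2S,3R,5S,6R)-3,5-dibromo-6-ethyloxane-2-carbaldehyde | O=C[C@@H]1O[C@H](CC)[C@@H](Br)C[C@H]1Br | intermediate
9 | (R)-epichlorohydrin, (2R)-2-(chloromethyl)oxirane | ClC[C@H]1CO1 | starting material
10 | (2R)-1-chloropent-4-yn-2-ol | C#CC[C@@H](O)CCl | intermediate
11 | alkenylzirconocene: (E)-Cp2Zr(Cl)–CH=CH–CH2–CH(OZrCp2Cl)–CH2Cl, (R) at the carbinol carbon | ClC[C@@H](C/C=C/[Zr](Cl)(C1C=CC=C1)C1C=CC=C1)O[Zr](Cl)(C1C=CC=C1)C1C=CC=C1 | intermediate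
12 | (2R,4E)-1-chloro-5-iodopent-4-en-2-ol | I/C=C/C[C@@H](O)CCl | intermediate
13 | (2R,4E)-1-chloro-7-(trimethylsilyl)hept-4-en-6-yn-2-ol | C[Si](C)(C)C#C/C=C/C[C@@H](O)CCl | intermediate
14 | (2R)-1-chloro-3-[(2R,3R)-3-[2-(trimethylsilyl)ethynyl]oxiran-2-yl]propan-2-ol | C[Si](C)(C)C#C[C@H]1O[C@@H]1C[C@@H](O)CCl | intermediate
15 | (2S,3R,5R)-5-(chloromethyl)-2-[2-(trimethylsilyl)ethynyl]oxolan-3-ol | C[Si](C)(C)C#C[C@@H]1O[C@@H](CCl)C[C@H]1O | intermediate
16 | (2S,3R,5R)-5-(iodomethyl)-2-[2-(trimethylsilyl)ethynyl]oxolan-3-ol | C[Si](C)(C)C#C[C@@H]1O[C@@H](CI)C[C@H]1O | intermediate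
17 | {[(2R,4R,5S)-4-hydroxy-5-[2-(trimethylsilyl)ethynyl]oxolan-2-yl]methyl}triphenylphosphonium iodide | [I-].C[Si](C)(C)C#C[C@@H]1O[C@@H](C[P+](c2ccccc2)(c2ccccc2)c2ccccc2)C[C@H]1O | intermediate
18 | O-trimethylsilyl ether of 17 | [I-].C[Si](C)(C)C#C[C@@H]1O[C@@H](C[P+](c2ccccc2)(c2ccccc2)c2ccccc2)C[C@H]1O[Si](C)(C)C | intermediate
19 | ylide derived from 18 (P=CH at the oxolane C2 substituent) | C[Si](C)(C)C#C[C@@H]1O[C@@H](C=P(c2ccccc2)(c2ccccc2)c2ccccc2)C[C@H]1O[Si](C)(C)C | intermediate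
20 | O,C-bis(trimethylsilyl) derivative of 21 | C[Si](C)(C)C#C[C@@H]1O[C@@H](/C=C\[C@@H]2O[C@H](CC)[C@@H](Br)C[C@H]2Br)C[C@H]1O[Si](C)(C)C | intermediate
21 | (2S,3R,5R)-5-[(Z)-2-[(2S,3R,5S,6R)-3,5-dibromo-6-ethyloxan-2-yl]ethenyl]-2-ethynyloxolan-3-ol | C#C[C@@H]1O[C@@H](/C=C\[C@@H]2O[C@H](CC)[C@@H](Br)C[C@H]2Br)C[C@H]1O | intermediate
22 | (1R,3S,4R,6S)-3-[(R)-bromo[(2R,3R,5S,6R)-3,5-dibromo-6-ethyloxan-2-yl]methyl]-6-ethynyl-2,5-dioxabicyclo[2.2.1]heptane | C#C[C@@H]1O[C@@H]2C[C@H]1O[C@@H]2[C@@H](Br)[C@@H]1O[C@H](CC)[C@@H](Br)C[C@H]1Br | target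

**Step count and risks**

Total steps: 12. Longest linear sequence: 7 (steps 1–5, 11, 12; the arm through steps 6–10 is equally long).

The three steps most likely to fail:

1. Step 4 (the proposed new step). Direct dibromination of the alkene, bromide attack at C9 instead of C10, or poor facial selectivity could each defeat it. The fallback uses known chemistry and sets out from 5. C3-selective bromide opening of the epoxy alcohol (MgBr2·OEt2, Et2O, −20 °C, or Ti(OiPr)4/Et2NH·HBr) gives (2S,3R,5E)-3-bromooct-5-ene-1,2-diol F1. Selective primary silylation (TBDPSCl, imidazole) gives (2S,3R,5E)-3-bromo-1-[(tert-butyldiphenylsilyl)oxy]oct-5-en-2-ol F2. 6-endo bromoetherification through an all-equatorial chair (TBCO, CH2Cl2; the 5-exo regioisomer is removed by chromatography) gives tert-butyl{[(2S,3R,5S,6R)-3,5-dibromo-6-ethyloxan-2-yl]methoxy}diphenylsilane F3. TBAF then returns the route to 7.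

2. Step 12. The wrong alkene face (C8 exo) or 6-endo closure would give isomers. The fallback sets out from 21 and fixes both new centres by catalyst control and SN2 chemistry. Thiyl-radical or iodine-catalysed photo-isomerisation (cat. PhSSPh, hν; Z recycled; the terminal alkyne is the weak point) gives the (E)-alkene isomer of 21 F4. Shi epoxidation (D-fructose-derived ketone) gives the (7R,8S)-trans-epoxide F5. CSA-catalysed 5-exo opening at C7 by the C4 hydroxyl, with inversion, gives the (8S)-alcohol F6, which is 22 with OH in place of the C8 bromine and the opposite configuration at C8. Bromination with inversion (CBr4, P(n-Oct)3, toluene, 70 °C) returns the route at 22.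

3. Step 11. The β-alkoxy ylide, the β-bromo aldehyde and the hindered partners could cost Z-selectivity or cause elimination. The fallback gives up the (Z)-alkene and sets out from 15 and 8. Thiolate displacement (1-phenyl-1H-tetrazole-5-thiol, K2CO3, cat. NaI, DMF, 80 °C) gives the tetrazolyl sulfide F7. Oxidation (H2O2, cat. ammonium molybdate, EtOH) gives the sulfone F8. Julia–Kocienski olefination with 8 in Barbier mode (LiHMDS, 2.1 equiv, THF, −78 °C) gives the (E)-alkene carrying the silylated alkyne F9. K2CO3/MeOH then gives F4, and the sequence through F5 and F6 described for step 12 returns the route at 22.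

**Further compounds**
F1 | step 4 | (2S,3R,5E)-3-bromooct-5-ene-1,2-diol | OC[C@H](O)[C@H](Br)C/C=C/CC
F2 | step 4 | (2S,3R,5E)-3-bromo-1-[(tert-butyldiphenylsilyl)oxy]oct-5-en-2-ol | CC(C)(C)[Si](c1ccccc1)(c1ccccc1)OC[C@H](O)[C@H](Br)C/C=C/CC
F3 | step 4 | tert-butyl{[(2S,3R,5S,6R)-3,5-dibromo-6-ethyloxan-2-yl]methoxy}diphenylsilane | CC(C)(C)[Si](c1ccccc1)(c1ccccc1)OC[C@@H]1O[C@H](CC)[C@@H](Br)C[C@H]1Br
F4 | step 12 | (2S,3R,5R)-5-[(E)-2-[(2S,3R,5S,6R)-3,5-dibromo-6-ethyloxan-2-yl]ethenyl]-2-ethynyloxolan-3-ol | C#C[C@@H]1O[C@@H](/C=C/[C@@H]2O[C@H](CC)[C@@H](Br)C[C@H]2Br)C[C@H]1O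
F5 | step 12 | (7R,8S)-trans-epoxide of F4: (2S,3R,5R)-5-[3-(3,5-dibromo-6-ethyloxan-2-yl)oxiran-2-yl]-2-ethynyloxolan-3-ol | C#C[C@@H]1O[C@@H]([C@H]2O[C@@H]2[C@@H]3O[C@H](CC)[C@@H](Br)C[C@H]3Br)C[C@H]1O
F6 | step 12 | (8S)-alcohol: 22 with OH in place of the C8 bromine and inverted C8 | C#C[C@@H]1O[C@@H]2C[C@H]1O[C@@H]2[C@H](O)[C@@H]1O[C@H](CC)[C@@H](Br)C[C@H]1Br
F7 | step 11 | (2S,3R,5R)-5-{[(1-phenyl-1H-tetrazol-5-yl)sulfanyl]methyl}-2-[2-(trimethylsilyl)ethynyl]oxolan-3-ol | C[Si](C)(C)C#C[C@@H]1O[C@@H](CSc2nnnn2-c2ccccc2)C[C@H]1O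
F8 | step 11 | (2S,3R,5R)-5-{[(1-phenyl-1H-tetrazol-5-yl)sulfonyl]methyl}-2-[2-(trimethylsilyl)ethynyl]oxolan-3-ol | C[Si](C)(C)C#C[C@@H]1O[C@@H](CS(=O)(=O)c2nnnn2-c2ccccc2)C[C@H]1O
F9 | step 11 | C-trimethylsilyl derivative of F4 | C[Si](C)(C)C#C[C@@H]1O[C@@H](/C=C/[C@@H]2O[C@H](CC)[C@@H](Br)C[C@H]2Br)C[C@H]1O
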